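**Retrosynthetic overview**

1. Feature: C3 of each dihydrobenzofuran is a diarylmethine next to an O–CH(aryl) carbon, and two of these C3 atoms are also ring atoms of the seven- and eight-membered carbocycles. Each is therefore the outcome of a 1,2-aryl shift in a stilbene, the two ring ones from cis-stilbenes in rings one atom larger.
2. Target ⇐ pentadecamethyl ether ⇐ triol ⇐ trialdehyde ⇐ tris(dimethyl acetal); the three trans-dihydrofurans are closed last, by acid, on 4-methoxybenzylic carbinols.
3. Tris-acetal ⇐ tris-stilbene by a threefold iodane-mediated oxidative aryl shift that contracts the eight- to the seven-membered and the nine- to the eight-membered ring.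
4. Tris-stilbene ⇐ octaarylhexane (chain C1–C6; aryl rings A on C1, B on C2, C on C4, E on C5, D on C6; 4-methoxyphenyl on C1, C3, C6). Ring A=B is closed by metathesis right after C2, ring C=D after C6 while ring E is still masked, and the open stilbene on ring E (to ring F) is made last by Horner–Wadsworth–Emmons olefination, so that no step has more than two styrenes to pair.
5. Chain ⇐ six Matteson homologations (carbon from CH2Cl2, aryl from a Grignard reagent) under control of 1,2-dicyclohexylethane-1,2-diol (DICHED), then exchange of the last boron for aryl by a boronate 1,2-shift. Ring order: eight-, nine-membered, contraction to seven and eight, three furans.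

Key step: step 24

Assumption: LiCHCl2 insertion into an (R,R)-DICHED boronic ester gives the (αS)-chloro boronic ester (CIP order Cl > C > B > H) and the (S,S)-ester gives its mirror image; the diol for each homologation is chosen on that basis.

**Route**

Step 1
Reactants: 1 3,5-dimethoxybenzaldehyde
Product: 2 2-bromo-3,5-dimethoxybenzaldehyde
Conditions: NBS, MeCN, 0 °C to rt
Reagents that add atoms: N-bromosuccinimide, O=C1CCC(=O)N1Br
Why: Electrophilic aromatic bromination; the position ortho to the aldehyde is para to one methoxy group and ortho to the other and is brominated before the position flanked by both methoxy groups.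

Step 2
Reactants: 2 2-bromo-3,5-dimethoxybenzaldehyde
Product: 3 2-bromo-1-ethenyl-3,5-dimethoxybenzene
Conditions: Ph3PCH3Br, KOtBu, THF, 0 °C to rt
Reagents that add atoms: methyltriphenylphosphonium bromide, C[P+](c1ccccc1)(c1ccccc1)c1ccccc1.[Br-]
Why: Wittig methylenation of the aryl aldehyde; the aryl bromide is inert to the ylide and becomes the Grignard handle of rings A and D.

Step 3
Reactants: 4 1-bromo-3,5-dimethoxybenzene
Product: 5 2-bromo-4,6-dimethoxybenzaldehyde
Conditions: POCl3, DMF, 0 to 100 °C; aq. NaOAc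
Reagents that add atoms: N,N-dimethylformamide, CN(C)C=O; water, O
Why: Vilsmeier–Haack formylation; the chloroiminium ion attacks para to one methoxy group and ortho to the other (next to bromine) rather than between the two methoxy groups.

Step 4
Reactants: 5 2-bromo-4,6-dimethoxybenzaldehyde
Product: 6 2-bromo-6-hydroxy-4-methoxybenzaldehyde
Conditions: BCl3 (1.2 equiv), CH2Cl2, −78 to 0 °C; H2O
Reagents that add atoms: none
Why: Chelation-controlled ether cleavage; BCl3 bound to the aldehyde oxygen removes only the methyl group of the ortho methoxy group.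

Step 5
Reactants: 6 2-bromo-6-hydroxy-4-methoxybenzaldehyde
Product: 7 2-bromo-4-methoxy-6-(propan-2-yloxy)benzaldehyde
Conditions: 2-bromopropane, K2CO3, DMF, 60 °C
Reagents that add atoms: 2-bromopropane, CC(C)Br
Why: Williamson etherification of the phenoxide; the isopropyl ether marks the oxygen that later becomes a furan oxygen and can be cleaved beside methyl ethers.

Step 6
Reactants: 7 2-bromo-4-methoxy-6-(propan-2-yloxy)benzaldehyde
Product: 8 1-bromo-2-ethenyl-5-methoxy-3-(propan-2-yloxy)benzene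
Conditions: Ph3PCH3Br, KOtBu, THF, 0 °C to rt
Reagents that add atoms: methyltriphenylphosphonium bromide, C[P+](c1ccccc1)(c1ccccc1)c1ccccc1.[Br-]
Why: Wittig methylenation; it gives the common aryl bromide of rings B and C.

Step 7
Reactants: 7 2-bromo-4-methoxy-6-(propan-2-yloxy)benzaldehyde
Product: 9 2-[2-bromo-4-methoxy-6-(propan-2-yloxy)phenyl]-1,3-dioxolane
Conditions: ethylene glycol, TsOH·H2O (cat.), toluene, reflux, Dean–Stark trap
Reagents that add atoms: ethane-1,2-diol, OCCO
Why: Acid-catalysed acetalisation driven by azeotropic removal of water; the dioxolane keeps the ring-E carbon inert to Grignard formation, to the homologations and to metathesis.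

Step 8
Reactants: 10 (4-methoxyphenyl)boronic acid
Product: 11 (4S,5S)-4,5-dicyclohexyl-2-(4-methoxyphenyl)-1,3,2-dioxaborolane
Conditions: (S,S)-DICHED, MgSO4, Et2O, rt
Reagents that add atoms: (1S,2S)-1,2-dicyclohexylethane-1,2-diol, O[C@@H](C1CCCCC1)[C@@H](O)C1CCCCC1
Why: Boronic ester formation from a boronic acid and a 1,2-diol; it installs the C2-symmetric director for the first two homologations.

Step 9
Reactants: 11 (4S,5S)-4,5-dicyclohexyl-2-(4-methoxyphenyl)-1,3,2-dioxaborolane; 12 dichloromethane; 3 2-bromo-1-ethenyl-3,5-dimethoxybenzene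
Product: 14 (S,S)-DICHED boronic ester of the (S)-(2-ethenyl-4,6-dimethoxyphenyl)(4-methoxyphenyl)methyl group (chain carbon C1), via α-chloro boronic ester 13 (not isolated)
Conditions: 12, n-BuLi, THF, −100 °C; then 11; ZnCl2, −100 °C to rt; then ArMgBr (from 3, Mg, THF), −78 °C to rt
Reagents that add atoms: none
Why: Matteson homologation; LiCHCl2 adds to boron, the ZnCl2-promoted 1,2-shift of the anisyl group gives the (R)-chloride under control of the (S,S)-diol, and the aryl Grignard reagent displaces chloride with inversion through a second boronate shift, which sets C1 as (S); the labile benzylic chloride is not isolated and a minor epimer would be removed as the diastereomeric ester.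

Step 10
Reactants: 14 C1 boronic ester; 12 dichloromethane; 8 1-bromo-2-ethenyl-5-methoxy-3-(propan-2-yloxy)benzene
Product: 16 (S,S)-DICHED boronic ester at C2 (C2 bears the ring-B aryl; C1 as in 14), via C2 α-chloro boronic ester 15 (not isolated)
Conditions: 12, n-BuLi, THF, −100 °C; then 14; ZnCl2, −100 °C to rt; then ArMgBr (from 8, Mg, THF), −78 °C to rt
Reagents that add atoms: none
Why: Matteson homologation with the same director; C1 migrates with retention, the diol fixes the new CHCl carbon and the ring-B Grignard reagent inverts it, which sets C2.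

Step 11
Reactants: 16 C2 boronic ester
Product: 17 eight-membered-ring boronic ester of (S,S)-DICHED (rings A and B joined by a cis CH=CH; boron on ring carbon C2)
Conditions: second-generation Grubbs catalyst RuCl2(PCy3)(H2IMes)(=CHPh) (5 mol%), CH2Cl2 (2 mM), 40 °C
Reagents that add atoms: none
Why: Ring-closing metathesis of the only two styrenes present, on the adjacent carbons C1 and C2, gives the dibenzo-fused eight-membered ring, whose size forces the cis alkene; the boronic ester is inert to the ruthenium carbene.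

Step 12
Reactants: 17 eight-membered-ring boronic ester of (S,S)-DICHED
Product: 19 eight-membered-ring boronic ester of (R,R)-DICHED, via potassium trifluoroborate 18 (not isolated)
Conditions: KHF2, MeOH/H2O, rt; then (R,R)-DICHED, TMSCl, K2CO3, MeCN, rt
Reagents that add atoms: (1R,2R)-1,2-dicyclohexylethane-1,2-diol, O[C@H](C1CCCCC1)[C@H](O)C1CCCCC1
Why: Diol exchange through the trifluoroborate (fluoride displaces the diol, TMSCl then strips fluoride in the presence of the new diol); the next centre needs the opposite director, and the C–B carbon is not touched.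

Step 13
Reactants: 19 eight-membered-ring boronic ester of (R,R)-DICHED; 12 dichloromethane; 20 4-bromoanisole
Product: 22 (R,R)-DICHED boronic ester at C3 (C3 bears 4-methoxyphenyl), via C3 α-chloro boronic ester 21 (not isolated)
Conditions: 12, n-BuLi, THF, −100 °C; then 19; ZnCl2, −100 °C to rt; then 4-MeOC6H4MgBr (from 20, Mg, THF), −78 °C to rt
Reagents that add atoms: none
Why: Matteson homologation under (R,R)-control; the ring carbon C2 migrates with retention and the 4-methoxyphenyl Grignard reagent inverts the (S)-chloride, which sets C3.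

Step 14
Reactants: 22 C3 boronic ester of (R,R)-DICHED
Product: 24 C3 boronic ester of (S,S)-DICHED, via potassium trifluoroborate 23 (not isolated)
Conditions: KHF2, MeOH/H2O, rt; then (S,S)-DICHED, TMSCl, K2CO3, MeCN, rt
Reagents that add atoms: (1S,2S)-1,2-dicyclohexylethane-1,2-diol, O[C@@H](C1CCCCC1)[C@@H](O)C1CCCCC1
Why: Diol exchange through the trifluoroborate; it sets up the director needed for C4 without touching C3.

Step 15
Reactants: 24 C3 boronic ester of (S,S)-DICHED; 12 dichloromethane; 8 1-bromo-2-ethenyl-5-methoxy-3-(propan-2-yloxy)benzene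
Product: 26 (S,S)-DICHED boronic ester at C4 (C4 bears the ring-C aryl with its vinyl group), via C4 α-chloro boronic ester 25 (not isolated)
Conditions: 12, n-BuLi, THF, −100 °C; then 24; ZnCl2 (1 equiv), −100 to 0 °C; then ArMgBr (from 8, Mg, THF), −78 °C to rt
Reagents that add atoms: none
Why: Matteson homologation under (S,S)-control sets C4; the ZnCl2 is limited and the shift is run cold so that the 4-methoxyphenyl group on C3 does not assist loss of chloride from the new CHCl carbon.

Step 16
Reactants: 26 C4 boronic ester of (S,S)-DICHED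
Product: 28 C4 boronic ester of (R,R)-DICHED, via potassium trifluoroborate 27 (not isolated)
Conditions: KHF2, MeOH/H2O, rt; then (R,R)-DICHED, TMSCl, K2CO3, MeCN, rt
Reagents that add atoms: (1R,2R)-1,2-dicyclohexylethane-1,2-diol, O[C@H](C1CCCCC1)[C@H](O)C1CCCCC1
Why: Diol exchange through the trifluoroborate; the carbonate keeps the medium neutral so that the electron-rich styrene of ring C is not protonated.

Step 17
Reactants: 28 C4 boronic ester of (R,R)-DICHED; 12 dichloromethane; 9 2-[2-bromo-4-methoxy-6-(propan-2-yloxy)phenyl]-1,3-dioxolane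
Product: 30 (R,R)-DICHED boronic ester at C5 (C5 bears the ring-E aryl with its dioxolane), via C5 α-chloro boronic ester 29 (not isolated)
Conditions: 12, n-BuLi, THF, −100 °C; then 28; ZnCl2, −100 °C to rt; then ArMgBr (from 9, Mg, THF), −78 °C to rt
Reagents that add atoms: none
Why: Matteson homologation under (R,R)-control; C4 migrates with retention and the ring-E Grignard reagent inverts the chloride, which sets C5.

Step 18
Reactants: 30 C5 boronic ester of (R,R)-DICHED; 12 dichloromethane; 3 2-bromo-1-ethenyl-3,5-dimethoxybenzene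
Product: 32 (R,R)-DICHED boronic ester at C6 (C6 bears the ring-D aryl with its vinyl group), via C6 α-chloro boronic ester 31 (not isolated)
Conditions: 12, n-BuLi, THF, −100 °C; then 30; ZnCl2, −100 °C to rt; then ArMgBr (from 3, Mg, THF), −78 °C to rt
Reagents that add atoms: none
Why: Matteson homologation with the same director sets C6 and leaves boron where the last 4-methoxyphenyl group is needed.

Step 19
Reactants: 32 C6 boronic ester of (R,R)-DICHED; 33 4-bromophenol
Product: 34 octaarylhexane phenol (4-hydroxyphenyl on C6 in place of boron)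
Conditions: 33, n-BuLi (2 equiv), THF, −78 °C to rt; then 32, −78 °C to rt; then Ph3BiF2, −78 °C to rt
Reagents that add atoms: none
Why: Stereospecific sp2–sp3 coupling of a secondary boronic ester with a para-lithiated phenolate; the aryllithium adds to boron, pentavalent bismuth (Ph3BiF2) activates the phenolate oxygen, C6 shifts from boron to the ipso carbon with retention and loss of the boron group re-aromatises the ring.

Step 20
Reactants: 34 octaarylhexane phenol
Product: 35 octaarylhexane (4-methoxyphenyl on C1, C3, C6; rings A=B in the eight-membered ring; vinyl on rings C and D; dioxolane on ring E)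
Conditions: MeI, K2CO3, DMF, rt
Reagents that add atoms: iodomethane, CI
Why: Williamson methylation of the only free phenol.

Step 21
Reactants: 35 octaarylhexane
Product: 36 nine-membered-ring cis-stilbene (rings C and D joined by cis CH=CH)
Conditions: second-generation Hoveyda–Grubbs catalyst RuCl2(H2IMes)(=CH-C6H4-2-OiPr) (10 mol%), toluene (1 mM), 80 °C
Reagents that add atoms: none
Why: Ring-closing metathesis of the only two styrenes left (rings C and D, on C4 and C6) closes the nine-membered ring with a cis alkene; ring E is masked as the dioxolane and the hindered ring stilbene from step 11 does not take part.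

Step 22
Reactants: 36 nine-membered-ring cis-stilbene
Product: 37 ring-E aldehyde
Conditions: 1 M HCl, THF, rt
Reagents that add atoms: water, O
Why: Acid-catalysed acetal hydrolysis; aryl methyl and isopropyl ethers and both ring stilbenes are stable to dilute acid.

Step 23
Reactants: 37 ring-E aldehyde; 38 diethyl [(3,5-dimethoxyphenyl)methyl]phosphonate
Product: 39 tris-stilbene (cis-stilbene in the eight-membered ring, cis-stilbene in the nine-membered ring, open trans-stilbene on ring E)
Conditions: 38, KOtBu, THF, 0 °C to rt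
Reagents that add atoms: none
Why: Horner–Wadsworth–Emmons olefination of the aryl aldehyde with the benzylphosphonate anion, which gives the trans-stilbene.

Step 24
Reactants: 39 tris-stilbene
Product: 40 tris(dimethyl acetal) with the seven- and eight-membered rings and three diarylmethine centres
Conditions: (R,R)-2,6-bis(1-methoxy-1-oxopropan-2-yloxy)phenyl-λ3-iodanediyl diacetate (3.6 equiv), BF3·OEt2, MeOH/CH2Cl2, −78 to −40 °C
Reagents that add atoms: methanol, CO
Why: Trivalent iodine, activated by BF3·OEt2, adds to each stilbene C=C, methanol adds anti at the carbon carrying the aryl with alkoxy groups ortho and para (rings B, C and E), this aryl then shifts to the neighbouring carbon through a phenonium ion as the iodoarene leaves, and methanol traps the oxocarbenium ion as the dimethyl acetal. The reaction type is the known oxidative 1,2-aryl rearrangement of stilbenes and cyclic styrenes to 2,2-diarylacetaldehyde acetals with aryl-λ3-iodanes, for which lactate-derived chiral reagents are established. The seven-membered ring arises by contraction of the eight-membered stilbene ring and the eight-membered ring by contraction of the nine-membered one: the migrating aryl carbon is a ring member, the alkene carbon that receives it stays in the ring and the other is extruded as the acetal carbon, and because both aryl groups are ring members either direction of shift gives the same constitution. The acyclic centre (future C3 of the ring-E furan) is set by the chiral iodane through its choice of alkene face, the shift inverting the carbon that carried iodine; the two ring centres are set by attack on the more open face of each cis-stilbene, fixed by the adjacent chain stereocentres, with the reagent antipode chosen to match (the (R,R)-reagent is written; its enantiomer is taken if a model trans-stilbene shows the opposite sense). The step needs alkene oxidation before arene oxidation, aryl shift before plain 1,2-dimethoxylation and trapping by methanol before the ortho isopropoxy oxygen: the stilbenes are the most electron-rich π bonds, the diacetate at low temperature is a mild oxidant, the ortho and para alkoxy groups favour the phenonium path, and methanol is the solvent. A centre that is set wrongly can be corrected at the aldehyde stage because its α-hydrogen is acidic.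

Step 25
Reactants: 40 tris(dimethyl acetal)
Product: 41 trialdehyde
Conditions: 2 M HCl, THF, 0 °C to rt
Reagents that add atoms: water, O
Why: Acetal hydrolysis to the three α,α-diaryl aldehydes; short, cold acid limits enolisation, while the acidic α-CH leaves room to equilibrate a mis-set centre if needed.

Step 26
Reactants: 41 trialdehyde; 20 4-bromoanisole
Product: 42 triol (three 4-methoxyphenyl carbinols; carbinol centres not controlled)
Conditions: La(C6H4-4-OMe)3 [from 20, Mg, THF, then LaCl3·2LiCl, one per three ArMgBr], THF, −78 to 0 °C; H2O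
Reagents that add atoms: tris(4-methoxyphenyl)lanthanum, COc1ccc(cc1)[La](c1ccc(OC)cc1)c1ccc(OC)cc1
Why: 1,2-Addition of an aryllanthanum reagent to the three aldehydes (LaCl3·2LiCl-mediated Grignard addition); one triaryllanthanum, made from three equivalents of the Grignard reagent and LaCl3·2LiCl, carries the three 4-methoxyphenyl groups that one molecule of 41 takes up, it is oxophilic and only weakly basic so that addition should outrun enolisation of the α,α-diaryl aldehydes, and the new carbinol centres need no control because they are ionised in the next step.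

Step 27
Reactants: 42 triol
Product: 43 pentadecamethyl ether of the target (three trans-2,3-diaryl-2,3-dihydrobenzofurans closed)
Conditions: BCl3, CH2Cl2, −78 to 0 °C; aq. NaHCO3
Reagents that add atoms: none
Why: BCl3 cleaves the secondary alkyl aryl ethers beside the methyl ethers and ionises the 4-methoxybenzylic carbinols, and each ortho oxygen closes onto the cation to the five-membered cyclic ether (acid-mediated dihydrobenzofuran closure); reversible ionisation of the benzylic C–O bond leads to the more stable trans arrangement at each furan.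

Step 28
Reactants: 43 pentadecamethyl ether
Product: 44 CNP0184494.1
Conditions: BBr3, CH2Cl2, −78 °C to rt; MeOH, then H2O
Reagents that add atoms: none
Why: BBr3 cleavage of all fifteen aryl methyl ethers (Lewis-acid demethylation); the benzylic ring ethers are kept by cold addition and short exposure.

**Compound list**

1 | 3,5-dimethoxybenzaldehyde | COc1cc(C=O)cc(OC)c1 | starting material
2 | 2-bromo-3,5-dimethoxybenzaldehyde | COc1cc(C=O)c(Br)c(OC)c1 | intermediate
3 | 2-bromo-1-ethenyl-3,5-dimethoxybenzene | C=Cc1cc(OC)cc(OC)c1Br | intermediate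
4 | 1-bromo-3,5-dimethoxybenzene | COc1cc(Br)cc(OC)c1 | starting material
5 | 2-bromo-4,6-dimethoxybenzaldehyde | COc1cc(Br)c(C=O)c(OC)c1 | intermediate
6 | 2-bromo-6-hydroxy-4-methoxybenzaldehyde | COc1cc(O)c(C=O)c(Br)c1 | intermediate
7 | 2-bromo-4-methoxy-6-(propan-2-yloxy)benzaldehyde | COc1cc(Br)c(C=O)c(OC(C)C)c1 | intermediate
8 | 1-bromo-2-ethenyl-5-methoxy-3-(propan-2-yloxy)benzene | C=Cc1c(Br)cc(OC)cc1OC(C)C | intermediate
9 | 2-[2-bromo-4-methoxy-6-(propan-2-yloxy)phenyl]-1,3-dioxolane | COc1cc(Br)c(C2OCCO2)c(OC(C)C)c1 | intermediate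
10 | (4-methoxyphenyl)boronic acid | COc1ccc(cc1)B(O)O | starting material
11 | (4S,5S)-4,5-dicyclohexyl-2-(4-methoxyphenyl)-1,3,2-dioxaborolane | COc1ccc(cc1)B1O[C@@H](C2CCCCC2)[C@H](C2CCCCC2)O1 | intermediate
12 | dichloromethane | ClCCl | starting material
13 | (4S,5S)-2-[(R)-chloro(4-methoxyphenyl)methyl]-4,5-dicyclohexyl-1,3,2-dioxaborolane | COc1ccc(cc1)[C@H](Cl)B1O[C@@H](C2CCCCC2)[C@H](C2CCCCC2)O1 | intermediate
14 | (S,S)-DICHED boronic ester of the (S)-(2-ethenyl-4,6-dimethoxyphenyl)(4-methoxyphenyl)methyl group (C1) | COc1ccc(cc1)[C@@H](c1c(OC)cc(OC)cc1C=C)B1O[C@@H](C2CCCCC2)[C@H](C2CCCCC2)O1 | intermediate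
15 | C2 α-chloro boronic ester of (S,S)-DICHED | COc1ccc(cc1)[C@@H](c1c(OC)cc(OC)cc1C=C)[C@H](Cl)B1O[C@@H](C2CCCCC2)[C@H](C2CCCCC2)O1 | intermediate
16 | C2 boronic ester of (S,S)-DICHED (rings A and B with vinyl groups) | COc1ccc(cc1)[C@@H](c1c(OC)cc(OC)cc1C=C)[C@@H](c1cc(OC)cc(OC(C)C)c1C=C)B1O[C@@H](C2CCCCC2)[C@H](C2CCCCC2)O1 | intermediate
17 | eight-membered-ring boronic ester of (S,S)-DICHED | COc1ccc(cc1)[C@H]3c4c(OC)cc(OC)cc4/C=C\c4c(OC(C)C)cc(OC)cc4[C@H]3B1O[C@@H](C2CCCCC2)[C@H](C2CCCCC2)O1 | intermediate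
18 | eight-membered-ring potassium trifluoroborate | COc1ccc(cc1)[C@H]3c4c(OC)cc(OC)cc4/C=C\c4c(OC(C)C)cc(OC)cc4[C@H]3[B-](F)(F)F.[K+] | intermediate
19 | eight-membered-ring boronic ester of (R,R)-DICHED | COc1ccc(cc1)[C@H]3c4c(OC)cc(OC)cc4/C=C\c4c(OC(C)C)cc(OC)cc4[C@H]3B1O[C@H](C2CCCCC2)[C@@H](C2CCCCC2)O1 | intermediate
20 | 4-bromoanisole | COc1ccc(Br)cc1 | starting material
21 | C3 α-chloro boronic ester of (R,R)-DICHED | COc1ccc(cc1)[C@H]3c4c(OC)cc(OC)cc4/C=C\c4c(OC(C)C)cc(OC)cc4[C@H]3[C@@H](Cl)B1O[C@H](C2CCCCC2)[C@@H](C2CCCCC2)O1 | intermediate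
22 | C3 boronic ester of (R,R)-DICHED | COc1ccc(cc1)[C@H]3c4c(OC)cc(OC)cc4/C=C\c4c(OC(C)C)cc(OC)cc4[C@H]3[C@H](c1ccc(OC)cc1)B1O[C@H](C2CCCCC2)[C@@H](C2CCCCC2)O1 | intermediate
23 | C3 potassium trifluoroborate | COc1ccc(cc1)[C@H]3c4c(OC)cc(OC)cc4/C=C\c4c(OC(C)C)cc(OC)cc4[C@H]3[C@H](c1ccc(OC)cc1)[B-](F)(F)F.[K+] | intermediate
24 | C3 boronic ester of (S,S)-DICHED | COc1ccc(cc1)[C@H]3c4c(OC)cc(OC)cc4/C=C\c4c(OC(C)C)cc(OC)cc4[C@H]3[C@H](c1ccc(OC)cc1)B1O[C@@H](C2CCCCC2)[C@H](C2CCCCC2)O1 | intermediate
25 | C4 α-chloro boronic ester of (S,S)-DICHED | COc1ccc(cc1)[C@H]3c4c(OC)cc(OC)cc4/C=C\c4c(OC(C)C)cc(OC)cc4[C@H]3[C@H](c1ccc(OC)cc1)[C@H](Cl)B1O[C@@H](C2CCCCC2)[C@H](C2CCCCC2)O1 | intermediate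
26 | C4 boronic ester of (S,S)-DICHED | COc1ccc(cc1)[C@H]3c4c(OC)cc(OC)cc4/C=C\c4c(OC(C)C)cc(OC)cc4[C@H]3[C@H](c1ccc(OC)cc1)[C@@H](c1cc(OC)cc(OC(C)C)c1C=C)B1O[C@@H](C2CCCCC2)[C@H](C2CCCCC2)O1 | intermediate
27 | C4 potassium trifluoroborate | COc1ccc(cc1)[C@H]3c4c(OC)cc(OC)cc4/C=C\c4c(OC(C)C)cc(OC)cc4[C@H]3[C@H](c1ccc(OC)cc1)[C@@H](c1cc(OC)cc(OC(C)C)c1C=C)[B-](F)(F)F.[K+] | intermediate
28 | C4 boronic ester of (R,R)-DICHED | COc1ccc(cc1)[C@H]3c4c(OC)cc(OC)cc4/C=C\c4c(OC(C)C)cc(OC)cc4[C@H]3[C@H](c1ccc(OC)cc1)[C@@H](c1cc(OC)cc(OC(C)C)c1C=C)B1O[C@H](C2CCCCC2)[C@@H](C2CCCCC2)O1 | intermediate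
29 | C5 α-chloro boronic ester of (R,R)-DICHED | COc1ccc(cc1)[C@H]3c4c(OC)cc(OC)cc4/C=C\c4c(OC(C)C)cc(OC)cc4[C@H]3[C@H](c1ccc(OC)cc1)[C@@H](c1cc(OC)cc(OC(C)C)c1C=C)[C@@H](Cl)B1O[C@H](C2CCCCC2)[C@@H](C2CCCCC2)O1 | intermediate
30 | C5 boronic ester of (R,R)-DICHED | COc1ccc(cc1)[C@H]3c4c(OC)cc(OC)cc4/C=C\c4c(OC(C)C)cc(OC)cc4[C@H]3[C@H](c1ccc(OC)cc1)[C@@H](c1cc(OC)cc(OC(C)C)c1C=C)[C@H](c1cc(OC)cc(OC(C)C)c1C1OCCO1)B1O[C@H](C2CCCCC2)[C@@H](C2CCCCC2)O1 | intermediate
31 | C6 α-chloro boronic ester of (R,R)-DICHED | COc1ccc(cc1)[C@H]3c4c(OC)cc(OC)cc4/C=C\c4c(OC(C)C)cc(OC)cc4[C@H]3[C@H](c1ccc(OC)cc1)[C@@H](c1cc(OC)cc(OC(C)C)c1C=C)[C@H](c1cc(OC)cc(OC(C)C)c1C1OCCO1)[C@@H](Cl)B1O[C@H](C2CCCCC2)[C@@H](C2CCCCC2)O1 | intermediate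
32 | C6 boronic ester of (R,R)-DICHED | COc1ccc(cc1)[C@H]3c4c(OC)cc(OC)cc4/C=C\c4c(OC(C)C)cc(OC)cc4[C@H]3[C@H](c1ccc(OC)cc1)[C@@H](c1cc(OC)cc(OC(C)C)c1C=C)[C@H](c1cc(OC)cc(OC(C)C)c1C1OCCO1)[C@H](c1c(OC)cc(OC)cc1C=C)B1O[C@H](C2CCCCC2)[C@@H](C2CCCCC2)O1 | intermediate
33 | 4-bromophenol | Oc1ccc(Br)cc1 | starting material
34 | octaarylhexane phenol | COc1ccc(cc1)[C@H]3c4c(OC)cc(OC)cc4/C=C\c4c(OC(C)C)cc(OC)cc4[C@H]3[C@H](c1ccc(OC)cc1)[C@@H](c1cc(OC)cc(OC(C)C)c1C=C)[C@H](c1cc(OC)cc(OC(C)C)c1C1OCCO1)[C@H](c1c(OC)cc(OC)cc1C=C)c1ccc(O)cc1 | intermediate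
35 | octaarylhexane | COc1ccc(cc1)[C@H]3c4c(OC)cc(OC)cc4/C=C\c4c(OC(C)C)cc(OC)cc4[C@H]3[C@H](c1ccc(OC)cc1)[C@@H](c1cc(OC)cc(OC(C)C)c1C=C)[C@H](c1cc(OC)cc(OC(C)C)c1C1OCCO1)[C@H](c1c(OC)cc(OC)cc1C=C)c1ccc(OC)cc1 | intermediate
36 | nine-membered-ring cis-stilbene with ring-E dioxolane | COc1ccc(cc1)[C@H]3c4c(OC)cc(OC)cc4/C=C\c4c(OC(C)C)cc(OC)cc4[C@H]3[C@H](c1ccc(OC)cc1)[C@@H]2[C@H](c1cc(OC)cc(OC(C)C)c1C1OCCO1)[C@@H](c1ccc(OC)cc1)c1c(OC)cc(OC)cc1/C=C\c1c2cc(OC)cc1OC(C)C | intermediate
37 | ring-E aldehyde | COc1ccc(cc1)[C@H]3c4c(OC)cc(OC)cc4/C=C\c4c(OC(C)C)cc(OC)cc4[C@H]3[C@H](c1ccc(OC)cc1)[C@@H]2[C@H](c1cc(OC)cc(OC(C)C)c1C=O)[C@@H](c1ccc(OC)cc1)c1c(OC)cc(OC)cc1/C=C\c1c2cc(OC)cc1OC(C)C | intermediate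
38 | diethyl [(3,5-dimethoxyphenyl)methyl]phosphonate | CCOP(=O)(Cc1cc(OC)cc(OC)c1)OCC | starting material
39 | tris-stilbene (key-step precursor) | COc1ccc([C@H]2c3c(OC)cc(OC)cc3/C=C\c4c(cc(OC)cc4[C@H]2[C@H](c2ccc(OC)cc2)[C@H]2c4cc(OC)cc(OC(C)C)c4/C=C\c4cc(OC)cc(OC)c4[C@H](c4ccc(OC)cc4)[C@H]2c2cc(OC)cc(OC(C)C)c2/C=C/c2cc(OC)cc(OC)c2)OC(C)C)cc1 | intermediate
40 | tris(dimethyl acetal) (key-step product) | COc1ccc([C@H]2c3c(OC)cc(OC)cc3[C@@H](C(OC)OC)c4c(cc(OC)cc4[C@H]2[C@H](c2ccc(OC)cc2)[C@H]2c4cc(OC)cc(OC(C)C)c4[C@H](C(OC)OC)c4cc(OC)cc(OC)c4[C@H](c4ccc(OC)cc4)[C@H]2c2cc(OC)cc(OC(C)C)c2[C@H](C(OC)OC)c2cc(OC)cc(OC)c2)OC(C)C)cc1 | intermediate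
41 | trialdehyde | COc1ccc([C@H]2c3c(OC)cc(OC)cc3[C@@H](C=O)c4c(cc(OC)cc4[C@H]2[C@H](c2ccc(OC)cc2)[C@H]2c4cc(OC)cc(OC(C)C)c4[C@H](C=O)c4cc(OC)cc(OC)c4[C@H](c4ccc(OC)cc4)[C@H]2c2cc(OC)cc(OC(C)C)c2[C@H](C=O)c2cc(OC)cc(OC)c2)OC(C)C)cc1 | intermediate
42 | triol (carbinol centres undefined) | COc1ccc([C@H]2c3c(OC)cc(OC)cc3[C@@H](C(O)c5ccc(OC)cc5)c4c(cc(OC)cc4[C@H]2[C@H](c2ccc(OC)cc2)[C@H]2c4cc(OC)cc(OC(C)C)c4[C@H](C(O)c5ccc(OC)cc5)c4cc(OC)cc(OC)c4[C@H](c4ccc(OC)cc4)[C@H]2c2cc(OC)cc(OC(C)C)c2[C@H](C(O)c5ccc(OC)cc5)c2cc(OC)cc(OC)c2)OC(C)C)cc1 | intermediate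
43 | pentadecamethyl ether of the target | COc1ccc([C@H]2c3c(OC)cc(OC)cc3[C@@H]3c4c(cc(OC)cc4[C@H]2[C@H](c2ccc(OC)cc2)[C@H]2c4cc(OC)cc5c4[C@@H](c4cc(OC)cc(OC)c4[C@H](c4ccc(OC)cc4)[C@H]2c2cc(OC)cc4c2[C@@H](c2cc(OC)cc(OC)c2)[C@H](c2ccc(OC)cc2)O4)[C@H](c2ccc(OC)cc2)O5)O[C@H]3c2ccc(OC)cc2)cc1 | intermediate
44 | CNP0184494.1 | Oc1ccc([C@H]2c3c(O)cc(O)cc3[C@@H]3c4c(cc(O)cc4[C@H]2[C@H](c2ccc(O)cc2)[C@H]2c4cc(O)cc5c4[C@@H](c4cc(O)cc(O)c4[C@H](c4ccc(O)cc4)[C@H]2c2cc(O)cc4c2[C@@H](c2cc(O)cc(O)c2)[C@H](c2ccc(O)cc2)O4)[C@H](c2ccc(O)cc2)O5)O[C@H]3c2ccc(O)cc2)cc1 | target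

**Totals and risks**

Total step count: 28. Longest linear sequence: 23 steps (steps 3, 4, 5, 6, then 10 to 28).

Steps most likely to fail:

Step 24. The iodane may attack the two ring stilbenes with poor facial selectivity, and oxidation of the electron-rich arenes or plain 1,2-dimethoxylation may compete with the aryl shift. Fallback: starting from 39, the three alkenes are epoxidised with dimethyldioxirane (acetone, 0 °C) to the tris-epoxide F1. BF3·OEt2 in CH2Cl2 at −78 °C then opens each epoxide at the benzylic carbon next to the dialkoxy aryl, and that aryl shifts (Meinwald rearrangement, with ring contraction in the two cyclic cases). This gives the trialdehyde 41 directly, where the route is rejoined.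

Step 19. The crowded boronate complex at C6 may not form, or the hindered secondary carbon may fail to shift to the aryl carbon. Fallback: starting from 32, the C6–B bond is coupled with 4-iodoanisole in a stereoretentive Suzuki–Miyaura reaction (Pd2(dba)3, PPh3, Ag2O, DME, 85 °C). This gives 35 directly, so that steps 19 and 20 are both bypassed; no new compound arises on the way (F0).

Step 21. Closure of the nine-membered ring may be outrun by intermolecular metathesis of the two styrenes. Fallback: starting from 35, the two terminal styrenes are cleaved to aldehydes by Lemieux–Johnson oxidation (OsO4 cat., NaIO4, 2,6-lutidine, dioxane/H2O; the hindered ring stilbene should react more slowly) to give the dialdehyde F2. An intramolecular McMurry coupling with low-valent titanium (TiCl3(DME)1.5, Zn–Cu couple, DME, reflux, slow addition) then closes the nine-membered ring to 36, where the route is rejoined.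

Further compounds
F1 | step 24 | tris-epoxide of 39 (epoxide centres set by the face attacked) | COc1ccc([C@H]2c3c(OC)cc(OC)cc3C5OC5c4c(cc(OC)cc4[C@H]2[C@H](c2ccc(OC)cc2)[C@H]2c4cc(OC)cc(OC(C)C)c4C5OC5c4cc(OC)cc(OC)c4[C@H](c4ccc(OC)cc4)[C@H]2c2cc(OC)cc(OC(C)C)c2C2OC2c2cc(OC)cc(OC)c2)OC(C)C)cc1
F0 | step 19 | none | none
F2 | step 21 | dialdehyde from 35 (formyl groups on rings C and D) | COc1ccc(cc1)[C@H]3c4c(OC)cc(OC)cc4/C=C\c4c(OC(C)C)cc(OC)cc4[C@H]3[C@H](c1ccc(OC)cc1)[C@@H](c1cc(OC)cc(OC(C)C)c1C=O)[C@H](c1cc(OC)cc(OC(C)C)c1C1OCCO1)[C@H](c1c(OC)cc(OC)cc1C=O)c1ccc(OC)cc1
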